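**Plan**
- Rings: A and F are the terminal 2,4,6-trihydroxyphenyl rings, B and D the phloroglucinol rings bonded to them, C the central ring, E the 3,4,5-trihydroxyphenoxy ring.
- Cuts: the twelve O–CH3 bonds; in ring B and in ring D the C–C bond between the carbon bearing the ring C oxygen and its C–OH neighbour (retro-Claisen); C4–C5 of each chain; the two ArO–CH2 bonds; the ring C–O–ring E bond.
- Enabling feature: in rings B and D the three C–O carbons alternate with C(O–ring C), a CH and C(ring A or F). This is the pattern of a folded 6-aryloxy-2-aryl-3,5-dioxohexanoate, carried here with C3 as its methyl enol ether so that the ether-bearing carbon can act as the enolate.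
- Forward: ring A/F piece 1 to 4 (steps 1–3); ring C–E piece 5 to 16 (steps 4–8); union by twofold acylation (step 9); rings B and D closed together (step 10); global demethylation (step 11).
- Stereochemistry: the target has no stereocentre and no stereogenic axis, so nothing has to be set.

Key step: step 10

Remark: chain numbering in 17 is C1 ester carbon, C2 aryl-bearing carbon, C3 methoxy-bearing carbon, C4 CH2, C5 ketone, C6 OCH2. Compound 3 is racemic and enolisable. Compounds 4, 17 and 18 are expected as mixtures of double-bond isomers and are drawn without geometry; this is assumed harmless because the dienolates of steps 9 and 10 erase the geometry. Steps 4, 8 and 9 are twofold reactions on one molecule: each consumes two equivalents of its partner, and the second equivalent is entered where the atoms it supplies are accounted for.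

**Step 1**
Reactants: 1 2,4,6-trimethoxyphenylacetic acid
Product: 2 methyl 2-(2,4,6-trimethoxyphenyl)acetate
Conditions: MeOH, catalytic H2SO4, reflux
Reagents that add atoms: methanol, SMILES CO
Why: Fischer esterification of an unhindered arylacetic acid in excess methanol should go to completion, and the trimethoxyarene is inert to catalytic acid in methanol.

**Step 2**
Reactants: 2 methyl 2-(2,4,6-trimethoxyphenyl)acetate
Product: 3 methyl 3-oxo-2-(2,4,6-trimethoxyphenyl)butanoate (racemic; keto–enol mixture)
Conditions: LiN(SiMe3)2 (2.2 equiv), THF, −78 °C; AcCl, −78 to 0 °C; aq. NH4Cl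
Reagents that add atoms: acetyl chloride, SMILES CC(=O)Cl
Why: This is a crossed Claisen C-acylation of the lithium ester enolate by acetyl chloride, in which the second equivalent of LiN(SiMe3)2 converts the more acidic β-keto ester into its enolate as it forms and so prevents proton exchange and double acylation.

**Step 3**
Reactants: 3 methyl 3-oxo-2-(2,4,6-trimethoxyphenyl)butanoate
Product: 4 methyl 3-methoxy-2-(2,4,6-trimethoxyphenyl)but-2-enoate (E/Z mixture)
Conditions: HC(OMe)3 (excess, neat), catalytic p-TsOH, 50 °C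
Reagents that add atoms: trimethyl orthoformate, SMILES COC(OC)OC
Why: Acid-catalysed enol ether formation from a β-keto ester with an orthoformate as methyl donor and water scavenger should methylate the ketone oxygen only, which avoids the C-methylation open to the enolate and leaves C4 as the one acidic position.

**Step 4**
Reactants: 5 2,6-difluoro-4-methoxybenzaldehyde
Product: 7 2,6-bis(benzyloxy)-4-methoxybenzaldehyde, via 2-benzyloxy-6-fluoro-4-methoxybenzaldehyde 6 (not isolated)
Conditions: BnOH (2.4 equiv), NaH (2.4 equiv), DMF, 0 to 60 °C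
Reagents that add atoms: benzyl alcohol (two equivalents are incorporated, one per fluoride), SMILES OCc1ccccc1
Why: Twofold nucleophilic aromatic substitution (addition–elimination through formyl-stabilised Meisenheimer anions) should replace both fluorides ortho to the aldehyde by benzyl oxide, the aldehyde being masked only reversibly as its hemiacetal alkoxide.

**Step 5**
Reactants: 7 2,6-bis(benzyloxy)-4-methoxybenzaldehyde
Product: 9 2,6-bis(benzyloxy)-4-methoxyphenol, via aryl formate 8 (not isolated)
Conditions: mCPBA, CH2Cl2, 0 °C to rt; then KOH, MeOH–H2O, rt; aq. HCl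
Reagents that add atoms: mCPBA, SMILES OOC(=O)c1cccc(Cl)c1
Why: In this Dakin oxidation, a Baeyer–Villiger reaction in which the electron-rich 2,4,6-trioxygenated aryl group migrates in preference to hydrogen, the peracid should give the aryl formate, which the hydroxide then saponifies to the phenol.

**Step 6**
Reactants: 9 2,6-bis(benzyloxy)-4-methoxyphenol; 10 5-iodo-1,2,3-trimethoxybenzene
Product: 11 1,3-bis(benzyloxy)-5-methoxy-2-(3,4,5-trimethoxyphenoxy)benzene
Conditions: CuI (10 mol %), picolinic acid (20 mol %), K3PO4, DMSO, 90 °C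
Reagents that add atoms: none
Why: The Ullmann diaryl ether synthesis with CuI and picolinic acid is suited to di-ortho-substituted phenols, the aryl iodide is unhindered, and benzyl and methyl ethers are inert under these conditions.

**Step 7**
Reactants: 11 1,3-bis(benzyloxy)-5-methoxy-2-(3,4,5-trimethoxyphenoxy)benzene
Product: 13 5-methoxy-2-(3,4,5-trimethoxyphenoxy)benzene-1,3-diol, via monobenzyl ether 12 (not isolated)
Conditions: H2 (1 atm), 10% Pd/C, EtOAc–MeOH, rt
Reagents that add atoms: none
Why: Hydrogenolysis over Pd/C should cleave the two benzyl–oxygen bonds only, since diaryl and methyl aryl ethers are stable to it, and so frees exactly the two hydroxyls that flank the ring E ether.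

**Step 8**
Reactants: 13 5-methoxy-2-(3,4,5-trimethoxyphenoxy)benzene-1,3-diol; 14 2-chloro-N-methoxy-N-methylacetamide (two equivalents react, one at each hydroxyl)
Product: 16 2,2'-{[5-methoxy-2-(3,4,5-trimethoxyphenoxy)-1,3-phenylene]bis(oxy)}bis(N-methoxy-N-methylacetamide), via monoalkylated phenol 15 (not isolated)
Conditions: 14 (2.3 equiv), K2CO3 (3 equiv), catalytic KI, DMF, 60 °C
Reagents that add atoms: 2-chloro-N-methoxy-N-methylacetamide (the second equivalent of 14, which alkylates phenol 15), SMILES CON(C)C(=O)CCl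
Why: Williamson O-alkylation of the two phenoxides by the α-chloro amide, speeded by iodide exchange, should be clean because carbonate is too weak a base to enolise the amide and the N-methoxy-N-methylamide does not react with phenoxide.

**Step 9**
Reactants: 16 2,2'-{[5-methoxy-2-(3,4,5-trimethoxyphenoxy)-1,3-phenylene]bis(oxy)}bis(N-methoxy-N-methylacetamide); 4 methyl 3-methoxy-2-(2,4,6-trimethoxyphenyl)but-2-enoate (two equivalents react, one at each amide)
Product: 17 dimethyl 6,6'-{[5-methoxy-2-(3,4,5-trimethoxyphenoxy)-1,3-phenylene]bis(oxy)}bis[3-methoxy-5-oxo-2-(2,4,6-trimethoxyphenyl)hex-2-enoate] (double-bond isomers)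
Conditions: 4 (2.6 equiv), LiN(i-Pr)2 (2.5 equiv), THF, −78 °C; then 16 (1 equiv), −78 to −30 °C; aq. NH4Cl
Reagents that add atoms: methyl 3-methoxy-2-(2,4,6-trimethoxyphenyl)but-2-enoate (the second equivalent of 4, which acylates at the second amide), SMILES COC(=O)C(=C(C)OC)c1c(OC)cc(OC)cc1OC
Why: γ-Deprotonation of the β-methoxy enoate gives a lithium dienolate that should add through its unhindered terminal carbon to each N-methoxy-N-methylamide (Claisen-type acylation), and because the chelated tetrahedral adducts persist until the quench no ketone is exposed to a second addition or to the base.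

**Step 10**
Reactants: 17 dimethyl 6,6'-{[5-methoxy-2-(3,4,5-trimethoxyphenoxy)-1,3-phenylene]bis(oxy)}bis[3-methoxy-5-oxo-2-(2,4,6-trimethoxyphenyl)hex-2-enoate]
Product: 19 3,3''-{[5-methoxy-2-(3,4,5-trimethoxyphenoxy)-1,3-phenylene]bis(oxy)}bis(2',4',6,6'-tetramethoxybiphenyl-2,4-diol), via monocyclised keto ester 18 (not isolated)
Conditions: NaOMe (excess), MeOH, reflux, under argon; then aq. HCl
Reagents that add atoms: none
Why: Methoxide reversibly removes a proton from C4 and from C6 of each chain, and the C6 enolate (the ketone α-carbon that carries the ring C oxygen) adds to the C1 ester carbonyl held cis to C4 on the C2=C3 enol ether; loss of methoxide gives a 6-aryloxycyclohexenedione that should tautomerise at once to the phenol, which makes each closure irreversible. The closest known reactions are the Claisen (Dieckmann-type) cyclisation of 5-oxo esters to cyclohexane-1,3-diones and the cyclisation of partly O-methylated poly-β-keto esters to phloroglucinol ethers. Ring B and ring D each close 6-exo-trig at the ester carbonyl, one after the other, through monocyclised 18. No stereocentre is formed. The selectivity needed is carbon over oxygen acylation and C6 over C4 as the nucleophile: C4 cannot reach C1 through a ring of workable size, and its enolate oxygen can only give the 4-methoxy-2-pyranone, which methoxide reopens, whereas the carbocyclic product is withdrawn as its phenoxide. Carrying the C3 carbonyl as a methyl enol ether is what secures this, since the chain then has no β-diketonate and no C2 proton, so the ester is not switched off as its own enolate and C4 and C6 should be of comparable acidity.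

**Step 11**
Reactants: 19 3,3''-{[5-methoxy-2-(3,4,5-trimethoxyphenoxy)-1,3-phenylene]bis(oxy)}bis(2',4',6,6'-tetramethoxybiphenyl-2,4-diol)
Product: 20 3,3''-{[5-hydroxy-2-(3,4,5-trihydroxyphenoxy)-1,3-phenylene]bis(oxy)}bis(biphenyl-2,2',4,4',6,6'-hexol) (CNP0279880.0)
Conditions: BBr3 (large excess), CH2Cl2, −78 °C to rt; then H2O
Reagents that add atoms: none
Why: BBr3 ether cleavage proceeds by coordination to each methoxy oxygen and SN2 removal of the methyl group by bromide, a path closed to the three diaryl ether oxygens, whose carbons are all sp2, so that hydrolysis of the aryl borates should give the hexadecaphenol with its skeleton intact.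

**Compound list**
1 | 2,4,6-trimethoxyphenylacetic acid | COc1cc(OC)c(CC(=O)O)c(OC)c1 | starting material
2 | methyl 2-(2,4,6-trimethoxyphenyl)acetate | COC(=O)Cc1c(OC)cc(OC)cc1OC | intermediate
3 | methyl 3-oxo-2-(2,4,6-trimethoxyphenyl)butanoate (racemic) | COC(=O)C(C(C)=O)c1c(OC)cc(OC)cc1OC | intermediate
4 | methyl 3-methoxy-2-(2,4,6-trimethoxyphenyl)but-2-enoate (E/Z mixture) | COC(=O)C(=C(C)OC)c1c(OC)cc(OC)cc1OC | intermediate
5 | 2,6-difluoro-4-methoxybenzaldehyde | COc1cc(F)c(C=O)c(F)c1 | starting material
6 | 2-benzyloxy-6-fluoro-4-methoxybenzaldehyde (not isolated) | COc1cc(F)c(C=O)c(OCc2ccccc2)c1 | intermediate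
7 | 2,6-bis(benzyloxy)-4-methoxybenzaldehyde | COc1cc(OCc2ccccc2)c(C=O)c(OCc2ccccc2)c1 | intermediate
8 | 2,6-bis(benzyloxy)-4-methoxyphenyl formate (not isolated) | COc1cc(OCc2ccccc2)c(OC=O)c(OCc2ccccc2)c1 | intermediate
9 | 2,6-bis(benzyloxy)-4-methoxyphenol | COc1cc(OCc2ccccc2)c(O)c(OCc2ccccc2)c1 | intermediate
10 | 5-iodo-1,2,3-trimethoxybenzene | COc1cc(I)cc(OC)c1OC | starting material
11 | 1,3-bis(benzyloxy)-5-methoxy-2-(3,4,5-trimethoxyphenoxy)benzene | COc1cc(OCc2ccccc2)c(Oc2cc(OC)c(OC)c(OC)c2)c(OCc2ccccc2)c1 | intermediate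
12 | 3-benzyloxy-5-methoxy-2-(3,4,5-trimethoxyphenoxy)phenol (not isolated) | COc1cc(O)c(Oc2cc(OC)c(OC)c(OC)c2)c(OCc2ccccc2)c1 | intermediate
13 | 5-methoxy-2-(3,4,5-trimethoxyphenoxy)benzene-1,3-diol | COc1cc(O)c(Oc2cc(OC)c(OC)c(OC)c2)c(O)c1 | intermediate
14 | 2-chloro-N-methoxy-N-methylacetamide | CON(C)C(=O)CCl | starting material
15 | 2-[3-hydroxy-5-methoxy-2-(3,4,5-trimethoxyphenoxy)phenoxy]-N-methoxy-N-methylacetamide (not isolated) | COc1cc(O)c(Oc2cc(OC)c(OC)c(OC)c2)c(OCC(=O)N(C)OC)c1 | intermediate
16 | 2,2'-{[5-methoxy-2-(3,4,5-trimethoxyphenoxy)-1,3-phenylene]bis(oxy)}bis(N-methoxy-N-methylacetamide) | COc1cc(OCC(=O)N(C)OC)c(Oc2cc(OC)c(OC)c(OC)c2)c(OCC(=O)N(C)OC)c1 | intermediate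
17 | dimethyl 6,6'-{[5-methoxy-2-(3,4,5-trimethoxyphenoxy)-1,3-phenylene]bis(oxy)}bis[3-methoxy-5-oxo-2-(2,4,6-trimethoxyphenyl)hex-2-enoate] (double-bond isomers) | COc1cc(OCC(=O)CC(OC)=C(C(=O)OC)c2c(OC)cc(OC)cc2OC)c(Oc2cc(OC)c(OC)c(OC)c2)c(OCC(=O)CC(OC)=C(C(=O)OC)c2c(OC)cc(OC)cc2OC)c1 | intermediate
18 | methyl 6-{3-[(2,4-dihydroxy-2',4',6,6'-tetramethoxybiphenyl-3-yl)oxy]-5-methoxy-2-(3,4,5-trimethoxyphenoxy)phenoxy}-3-methoxy-5-oxo-2-(2,4,6-trimethoxyphenyl)hex-2-enoate (not isolated) | COc1cc(Oc2c(O)cc(OC)c(-c3c(OC)cc(OC)cc3OC)c2O)c(Oc2cc(OC)c(OC)c(OC)c2)c(OCC(=O)CC(OC)=C(C(=O)OC)c2c(OC)cc(OC)cc2OC)c1 | intermediate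
19 | 3,3''-{[5-methoxy-2-(3,4,5-trimethoxyphenoxy)-1,3-phenylene]bis(oxy)}bis(2',4',6,6'-tetramethoxybiphenyl-2,4-diol) | COc1cc(Oc2c(O)cc(OC)c(-c3c(OC)cc(OC)cc3OC)c2O)c(Oc2cc(OC)c(OC)c(OC)c2)c(Oc2c(O)cc(OC)c(-c3c(OC)cc(OC)cc3OC)c2O)c1 | intermediate
20 | 3,3''-{[5-hydroxy-2-(3,4,5-trihydroxyphenoxy)-1,3-phenylene]bis(oxy)}bis(biphenyl-2,2',4,4',6,6'-hexol), CNP0279880.0 | Oc1cc(O)c(-c2c(O)cc(O)c(Oc3cc(O)cc(Oc4c(O)cc(O)c(-c5c(O)cc(O)cc5O)c4O)c3Oc3cc(O)c(O)c(O)c3)c2O)c(O)c1 | target

**Step count**
Total: 11 steps. Longest linear sequence: 8 steps (5 to 20, steps 4–11).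

**Steps most likely to fail**

Step 10. Enolisation may stay almost wholly at C4, so that the ether-bearing carbon is too rarely the nucleophile and the chains are lost to pyranone formation, retro-Claisen cleavage of the C4–C5 bond and slow base degradation before both rings have closed. The fallback folds the chain the other way round: the benzylic carbon becomes the nucleophile and the ester sits on the ether-bearing carbon, so the same rings arise by the same kind of Claisen closure. It sets out from diol 13 and acid 1 and comes back to the route at target 20. Diol 13 is alkylated twice with methyl 2-chloro-3-oxobutanoate (K2CO3, acetone) to give dimethyl 2,2'-{[5-methoxy-2-(3,4,5-trimethoxyphenoxy)-1,3-phenylene]bis(oxy)}bis(3-oxobutanoate) F1, which HC(OMe)3 and catalytic p-TsOH convert into the bis(3-methoxybut-2-enoate) F2. Acid 1 is turned with 1,1'-carbonyldiimidazole and MeNHOMe·HCl into N-methoxy-N-methyl-2-(2,4,6-trimethoxyphenyl)acetamide F3. The bis(dienolate) made from F2 with LiN(i-Pr)2 at −78 °C is acylated by two equivalents of F3 to give the bis[3-methoxy-5-oxo-6-(2,4,6-trimethoxyphenyl)hex-2-enoate] F4. NaOMe in refluxing MeOH should then close both rings to 3,3''-{[5-methoxy-2-(3,4,5-trimethoxyphenoxy)-1,3-phenylene]bis(oxy)}bis(2',4,4',6'-tetramethoxybiphenyl-2,6-diol) F5, an isomer of 19 that differs only in which ring B and ring D oxygen is methylated. BBr3 as in step 11 converts F5 into target 20.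

Step 9. Proton transfer from the OCH2 groups of 16 to the dienolate, or stalling after the first of the two additions on the crowded bis(amide), would leave half-acylated material. The fallback makes the carbon–carbon bond on the small amide first. It sets out from 4: its lithium dienolate is acylated by 14 at −78 °C to give methyl 6-chloro-3-methoxy-5-oxo-2-(2,4,6-trimethoxyphenyl)hex-2-enoate F6. Diol 13 is then alkylated twice with F6 (K2CO3, catalytic KI, acetone), which comes back to the route at 17.

Step 11. Cleavage of twelve methyl ethers may stop short at the most hindered positions, and the free hexadecaphenol may be lost by air oxidation and adsorption during purification. The fallback sets out from 19 and isolates the product in protected form. The crude material from the BBr3 treatment is acetylated (Ac2O, pyridine, DMAP) to the hexadecaacetate of 20 F7, which can be chromatographed and separated from under-demethylated material. Acid methanolysis under argon (HCl generated from AcCl in MeOH) then releases 20, where the fallback rejoins the route.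

**Further compounds**
F1 | step 10 | dimethyl 2,2'-{[5-methoxy-2-(3,4,5-trimethoxyphenoxy)-1,3-phenylene]bis(oxy)}bis(3-oxobutanoate) | COc1cc(OC(C(C)=O)C(=O)OC)c(Oc2cc(OC)c(OC)c(OC)c2)c(OC(C(C)=O)C(=O)OC)c1
F2 | step 10 | dimethyl 2,2'-{[5-methoxy-2-(3,4,5-trimethoxyphenoxy)-1,3-phenylene]bis(oxy)}bis(3-methoxybut-2-enoate) | COc1cc(OC(C(=O)OC)=C(C)OC)c(Oc2cc(OC)c(OC)c(OC)c2)c(OC(C(=O)OC)=C(C)OC)c1
F3 | step 10 | N-methoxy-N-methyl-2-(2,4,6-trimethoxyphenyl)acetamide | CON(C)C(=O)Cc1c(OC)cc(OC)cc1OC
F4 | step 10 | dimethyl 2,2'-{[5-methoxy-2-(3,4,5-trimethoxyphenoxy)-1,3-phenylene]bis(oxy)}bis[3-methoxy-5-oxo-6-(2,4,6-trimethoxyphenyl)hex-2-enoate] | COc1cc(OC(C(=O)OC)=C(CC(=O)Cc2c(OC)cc(OC)cc2OC)OC)c(Oc2cc(OC)c(OC)c(OC)c2)c(OC(C(=O)OC)=C(CC(=O)Cc2c(OC)cc(OC)cc2OC)OC)c1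
F5 | step 10 | 3,3''-{[5-methoxy-2-(3,4,5-trimethoxyphenoxy)-1,3-phenylene]bis(oxy)}bis(2',4,4',6'-tetramethoxybiphenyl-2,6-diol) | COc1cc(Oc2c(OC)cc(O)c(-c3c(OC)cc(OC)cc3OC)c2O)c(Oc2cc(OC)c(OC)c(OC)c2)c(Oc2c(OC)cc(O)c(-c3c(OC)cc(OC)cc3OC)c2O)c1
F6 | step 9 | methyl 6-chloro-3-methoxy-5-oxo-2-(2,4,6-trimethoxyphenyl)hex-2-enoate | COC(=O)C(=C(CC(=O)CCl)OC)c1c(OC)cc(OC)cc1OC
F7 | step 11 | hexadecaacetate of 20 | CC(=O)Oc1cc(OC(C)=O)c(-c2c(OC(C)=O)cc(OC(C)=O)c(Oc3cc(OC(C)=O)cc(Oc4c(OC(C)=O)cc(OC(C)=O)c(-c5c(OC(C)=O)cc(OC(C)=O)cc5OC(C)=O)c4OC(C)=O)c3Oc3cc(OC(C)=O)c(OC(C)=O)c(OC(C)=O)c3)c2OC(C)=O)c(OC(C)=O)c1
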